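**Plan**
- Flavone numbering is used for all atoms that end up in rings A and C. The retrosynthesis first removes the 4′-O-benzyl group, then cuts C5–C6 of ring A, then C7–C8 (the acetyl group), then the pyranone bonds O1–C2 and C4–C4a, and last the C8a–C4a bond of a β-keto ester.
- Enabling feature: ring A is a masked 1,3,5-tricarbonyl whose carbons C4a and C8a already belong to pyranone ring C. The C4a=C8a double bond holds an ester on C4a (future C5) and a 1-substituted acetonyl arm on C8a (future C8, C7, C6) cis, and C8 already carries the side chain.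
- Forward order: glutarate chain, then β-keto ester, then ring C (with aryl ring B attached from the start), then acetylation at C8, then ring A by Claisen closure, then debenzylation.
- The single stereocentre comes from catalytic desymmetrisation of prochiral 3-phenylglutaric anhydride. Exchanging the two ester arms then puts the free acid on the arm that becomes C8.
- The benzylic centre is never enolisable, and the end game is kept neutral so that the 7-hydroxy acid neither lactonises nor scrambles to the 6-isomer.

Key step: step 9

Assumption: the hydroquinidine-derived catalyst (DHQD)2AQN is taken to open 1 at the enantiotopic carbonyl group that leads to the (S)-hemiester; if the sense proves opposite, its hydroquinine analogue (DHQ)2AQN is used in step 1 and nothing else changes.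

Step 1
Reactants: 1 3-phenylglutaric anhydride (4-phenyloxane-2,6-dione)
Product: 2 (3S)-5-methoxy-5-oxo-3-phenylpentanoic acid
Conditions: MeOH (10 equiv), (DHQD)2AQN [hydroquinidine anthraquinone-1,4-diyl diether] (10 mol %), Et2O, −40 °C
Reagents that add atoms: methanol, CO
Why: Alkaloid-catalysed alcoholytic desymmetrisation of a prochiral cyclic anhydride, in which the quinuclidine nitrogen of the catalyst delivers methanol by general-base catalysis to one of the two enantiotopic carbonyl groups and so should fix the benzylic centre as (S).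

Step 2
Reactants: 2 (3S)-5-methoxy-5-oxo-3-phenylpentanoic acid
Product: 3 1-tert-butyl 5-methyl (3R)-3-phenylpentanedioate
Conditions: Cl3CC(=NH)OtBu (2 equiv), BF3·OEt2 (cat.), CH2Cl2–cyclohexane, rt
Reagents that add atoms: tert-butyl 2,2,2-trichloroacetimidate, CC(C)(C)OC(=N)C(Cl)(Cl)Cl
Why: Acid-catalysed tert-butyl transfer from the trichloroacetimidate esterifies the free acid without touching the methyl ester or the non-enolisable stereocentre (the descriptor becomes (R) only because the priorities change).

Step 3
Reactants: 3 1-tert-butyl 5-methyl (3R)-3-phenylpentanedioate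
Product: 4 (3R)-5-tert-butoxy-5-oxo-3-phenylpentanoic acid
Conditions: LiOH·H2O (1.2 equiv), THF–H2O, 0 °C → rt; then 1 M HCl to pH 3 at 0 °C
Reagents that add atoms: lithium hydroxide, [Li+].[OH-]
Why: Saponification by acyl–oxygen cleavage is much faster at the unhindered methyl ester than at the tert-butyl ester, so the free acid now sits on the arm that was esterified in step 1 and will be extended towards ring A.

Step 4
Reactants: 4 (3R)-5-tert-butoxy-5-oxo-3-phenylpentanoic acid; 5 potassium 3-methoxy-3-oxopropanoate (potassium monomethyl malonate)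
Product: 8 7-tert-butyl 1-methyl (5R)-3-oxo-5-phenylheptanedioate, via acyl imidazolide 6 (not isolated), via acylmalonate half-ester 7 (not isolated)
Conditions: CDI (1,1′-carbonyldiimidazole, 1.1 equiv), THF, rt; then 5 (2 equiv) premixed with MgCl2 (1 equiv) in THF, rt → 40 °C; cold 1 M HCl work-up
Reagents that add atoms: none
Why: Masamune–Brooks homologation, in which the magnesium enolate of the malonate half-ester is C-acylated by the neutral acyl imidazolide and the adduct loses CO2, mild enough to spare the tert-butyl ester and to avoid the scrambling of the two arms through the cyclic anhydride that harsher acid activation of a glutarate half-ester can cause.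

Step 5
Reactants: 9 1-(benzyloxy)-4-iodobenzene; 10 propiolic acid (prop-2-ynoic acid)
Product: 11 3-[4-(benzyloxy)phenyl]prop-2-ynoic acid
Conditions: Pd(PPh3)4 (5 mol %), DBU (2.5 equiv), DMSO, 35 °C; then 1 M HCl
Reagents that add atoms: none
Why: Copper-free Sonogashira coupling of an aryl iodide with the terminal alkyne of propiolic acid, run near room temperature so that the arylpropiolate should not decarboxylate.

Step 6
Reactants: 8 7-tert-butyl 1-methyl (5R)-3-oxo-5-phenylheptanedioate; 11 3-[4-(benzyloxy)phenyl]prop-2-ynoic acid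
Product: 14 methyl 6-[4-(benzyloxy)phenyl]-2-[(2R)-4-tert-butoxy-4-oxo-2-phenylbutyl]-4-oxo-4H-pyran-3-carboxylate, via acid chloride 12 (not isolated), via ynone tricarbonyl 13 (not isolated)
Conditions: 11, (COCl)2, DMF (cat.), CH2Cl2, 0 °C → rt, volatiles removed; then 8, MgCl2 (1.1 equiv), pyridine (2.2 equiv), CH2Cl2, 0 °C → rt; dilute HCl wash; then DMAP (0.2 equiv), CH2Cl2, rt
Reagents that add atoms: none
Why: C-acylation of the chelated magnesium enolate of the β-keto ester by the ynoyl chloride is followed by 6-endo-dig oxa-Michael addition of the ketone enol oxygen to the ynone (the reaction type behind γ-pyrone formation from acetylenic acid chlorides and β-keto esters and flavone formation from 2-hydroxyaryl ynones), with DMAP as nucleophilic catalyst and attack at the aryl-bearing alkyne carbon as the only conjugate mode.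

Step 7
Reactants: 14 methyl 6-[4-(benzyloxy)phenyl]-2-[(2R)-4-tert-butoxy-4-oxo-2-phenylbutyl]-4-oxo-4H-pyran-3-carboxylate; 15 N-methoxy-N-methylacetamide
Product: 16 methyl 2-[(2S)-1-acetyl-4-tert-butoxy-4-oxo-2-phenylbutyl]-6-[4-(benzyloxy)phenyl]-4-oxo-4H-pyran-3-carboxylate (both epimers at the acetyl-bearing carbon)
Conditions: LiN(SiMe3)2 (1.2 equiv), THF, −78 °C; then 15 (1.5 equiv), −78 → 0 °C; cold 0.5 M HCl quench
Reagents that add atoms: none
Why: Lateral (vinylogous) deprotonation of the 2-alkyl-4-pyranone, whose CH2 is activated through the ring by the C4 carbonyl and the 3-ester, gives a dienolate that is C-acylated at the exocyclic carbon by the Weinreb amide, the chelated tetrahedral adduct preventing over-reaction; the new centre forms as both epimers, which is immaterial because it becomes aromatic C8.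

Step 8
Reactants: 16 methyl 2-[(2S)-1-acetyl-4-tert-butoxy-4-oxo-2-phenylbutyl]-6-[4-(benzyloxy)phenyl]-4-oxo-4H-pyran-3-carboxylate
Product: 17 (3S)-4-{6-[4-(benzyloxy)phenyl]-3-(methoxycarbonyl)-4-oxo-4H-pyran-2-yl}-5-oxo-3-phenylhexanoic acid (both epimers at C4)
Conditions: CF3CO2H–CH2Cl2 (1:4), 0 °C → rt
Reagents that add atoms: none
Why: Acidolysis of the tert-butyl ester by alkyl–oxygen cleavage frees the side-chain acid, while the methyl ester, the benzyl aryl ether and the stereocentre should be inert to CF3CO2H at room temperature.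

Step 9
Reactants: 17 (3S)-4-{6-[4-(benzyloxy)phenyl]-3-(methoxycarbonyl)-4-oxo-4H-pyran-2-yl}-5-oxo-3-phenylhexanoic acid
Product: 18 (3R)-3-{2-[4-(benzyloxy)phenyl]-5,7-dihydroxy-4-oxo-4H-chromen-8-yl}-3-phenylpropanoic acid
Conditions: 17 added to LiN(iPr)2 (4.5 equiv), THF–DMPU, −78 → 0 °C; then cold 1 M HCl to pH 3
Reagents that add atoms: none
Why: LiN(iPr)2 first forms the lithium carboxylate, then removes the doubly activated C8–H and finally a proton of the acetyl methyl group (C6); the terminal enolate carbon C6 of this trianion adds to the carbonyl of the ring ester (C5), methoxide leaves, and the cyclohexenedione tautomerises at once to the 5,7-dihydroxy arene, which drives the reaction. The closest known reaction type is the intramolecular Claisen (Dieckmann-type) condensation of 2-acetonylbenzoates to naphthalene-1,3-diols and of polyketo esters to phloroglucinols, here with a pyranone in place of the benzene ring. Ring A closes in the 6-exo-trig mode (ring atoms C6, C7, C8, C8a, C4a, C5), helped by the C4a=C8a double bond of ring C, which holds the ester and the acetonyl arm cis. No stereocentre is created: the epimeric C8 becomes an aromatic carbon, and the benzylic centre, which has no acidic hydrogen, is carried through unchanged. The step needs chemoselectivity for the ring ester and regioselectivity for the 8-substituted flavone; the first is secured by the side chain being a carboxylate (not electrophilic and not enolised under these conditions, so neither a six-membered closure onto the side chain nor a second carbon nucleophile can arise), the second by C4a and C8a already belonging to ring C. Deprotonation at C8 before anything else also shuts off retro-Michael loss of the side chain and retro-Claisen loss of the acetyl group.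

Step 10
Reactants: 18 (3R)-3-{2-[4-(benzyloxy)phenyl]-5,7-dihydroxy-4-oxo-4H-chromen-8-yl}-3-phenylpropanoic acid
Product: 19 (3R)-3-[5,7-dihydroxy-2-(4-hydroxyphenyl)-4-oxo-4H-chromen-8-yl]-3-phenylpropanoic acid
Conditions: H2 (1 atm), 10% Pd/C, EtOAc–THF, rt
Reagents that add atoms: none
Why: Hydrogenolysis of the benzyl aryl ether over palladium on carbon is neutral, so the 7-hydroxy acid should stay open (no lactonisation to the dihydrocoumarin) and no acid is present to trigger Wessely–Moser migration of the 8-substituent.

**Compound list**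
1 | 3-phenylglutaric anhydride (4-phenyloxane-2,6-dione) | O=C1CC(c2ccccc2)CC(=O)O1 | starting material
2 | (3S)-5-methoxy-5-oxo-3-phenylpentanoic acid | OC(=O)C[C@H](c1ccccc1)CC(=O)OC | intermediate
3 | 1-tert-butyl 5-methyl (3R)-3-phenylpentanedioate | CC(C)(C)OC(=O)C[C@H](c1ccccc1)CC(=O)OC | intermediate
4 | (3R)-5-tert-butoxy-5-oxo-3-phenylpentanoic acid | CC(C)(C)OC(=O)C[C@H](c1ccccc1)CC(=O)O | intermediate
5 | potassium 3-methoxy-3-oxopropanoate (potassium monomethyl malonate) | COC(=O)CC(=O)[O-].[K+] | starting material
6 | tert-butyl (3R)-5-(1H-imidazol-1-yl)-5-oxo-3-phenylpentanoate (acyl imidazolide, formed in the flask) | CC(C)(C)OC(=O)C[C@H](c1ccccc1)CC(=O)n1ccnc1 | intermediate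
7 | (5R)-7-tert-butoxy-2-(methoxycarbonyl)-3,7-dioxo-5-phenylheptanoic acid (present as its magnesium salt, formed in the flask; C2 unassigned) | CC(C)(C)OC(=O)C[C@H](c1ccccc1)CC(=O)C(C(=O)O)C(=O)OC | intermediate
8 | 7-tert-butyl 1-methyl (5R)-3-oxo-5-phenylheptanedioate | CC(C)(C)OC(=O)C[C@H](c1ccccc1)CC(=O)CC(=O)OC | intermediate
9 | 1-(benzyloxy)-4-iodobenzene | Ic1ccc(OCc2ccccc2)cc1 | starting material
10 | propiolic acid (prop-2-ynoic acid) | C#CC(=O)O | starting material
11 | 3-[4-(benzyloxy)phenyl]prop-2-ynoic acid | OC(=O)C#Cc1ccc(OCc2ccccc2)cc1 | intermediate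
12 | 3-[4-(benzyloxy)phenyl]prop-2-ynoyl chloride (formed in the flask) | O=C(Cl)C#Cc1ccc(OCc2ccccc2)cc1 | intermediate
13 | 7-tert-butyl 1-methyl (5R)-2-{3-[4-(benzyloxy)phenyl]prop-2-ynoyl}-3-oxo-5-phenylheptanedioate (enolised, C2 unassigned; formed in the flask) | CC(C)(C)OC(=O)C[C@H](c1ccccc1)CC(=O)C(C(=O)OC)C(=O)C#Cc1ccc(OCc2ccccc2)cc1 | intermediate
14 | methyl 6-[4-(benzyloxy)phenyl]-2-[(2R)-4-tert-butoxy-4-oxo-2-phenylbutyl]-4-oxo-4H-pyran-3-carboxylate | CC(C)(C)OC(=O)C[C@H](c1ccccc1)Cc1oc(-c2ccc(OCc3ccccc3)cc2)cc(=O)c1C(=O)OC | intermediate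
15 | N-methoxy-N-methylacetamide | CON(C)C(C)=O | starting material
16 | methyl 2-[(2S)-1-acetyl-4-tert-butoxy-4-oxo-2-phenylbutyl]-6-[4-(benzyloxy)phenyl]-4-oxo-4H-pyran-3-carboxylate (both epimers at the acetyl-bearing carbon) | CC(C)(C)OC(=O)C[C@H](c1ccccc1)C(C(C)=O)c1oc(-c2ccc(OCc3ccccc3)cc2)cc(=O)c1C(=O)OC | intermediate
17 | (3S)-4-{6-[4-(benzyloxy)phenyl]-3-(methoxycarbonyl)-4-oxo-4H-pyran-2-yl}-5-oxo-3-phenylhexanoic acid (both epimers at C4) | OC(=O)C[C@H](c1ccccc1)C(C(C)=O)c1oc(-c2ccc(OCc3ccccc3)cc2)cc(=O)c1C(=O)OC | intermediate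
18 | (3R)-3-{2-[4-(benzyloxy)phenyl]-5,7-dihydroxy-4-oxo-4H-chromen-8-yl}-3-phenylpropanoic acid | OC(=O)C[C@H](c1ccccc1)c1c(O)cc(O)c2c(=O)cc(-c3ccc(OCc4ccccc4)cc3)oc12 | intermediate
19 | (3R)-3-[5,7-dihydroxy-2-(4-hydroxyphenyl)-4-oxo-4H-chromen-8-yl]-3-phenylpropanoic acid | O=C(O)C[C@H](c1ccccc1)c1c(O)cc(O)c2c(=O)cc(-c3ccc(O)cc3)oc12 | target

**Step count**
Total steps: 10. Longest linear sequence: 9 (steps 1–4 and 6–10; step 5 is a one-step side branch).

**Steps most likely to fail**

1. Step 9. The third deprotonation may be incomplete or occur α to the carboxylate instead of at the acetyl methyl group. The polyanion may also be poorly soluble, so that closure stalls and the acetyl group is lost on work-up. Fallback, from 16 back to 18: ring A is closed one step earlier on the tert-butyl ester under reversible, chelate-templated alkoxide conditions (Mg(OMe)2, MeOH, reflux, the magnesium-templated Claisen closure known for polyketo esters). No amide base is present to enolise the side-chain ester, the hindered ester resists the competing closure, and the aromatising closure is the sink. This should give tert-butyl (3R)-3-{2-[4-(benzyloxy)phenyl]-5,7-dihydroxy-4-oxo-4H-chromen-8-yl}-3-phenylpropanoate F1, whose ester is then cleaved with CF3CO2H–CH2Cl2 as in step 8, rejoining the route at 18.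

2. Step 7. C-acylation of the hindered, stabilised lateral anion by the amide may be sluggish, leaving time for proton transfer to the amide or enolisation of the side-chain ester. Fallback, from 14 back to 16: the same lithium dienolate (LiN(SiMe3)2, THF, −78 °C) is trapped with the far more electrophilic acetaldehyde in an aldol addition and quenched with AcOH at −78 °C, before the alkoxide can lactonise onto the ring ester. This should give tert-butyl (3S)-4-{6-[4-(benzyloxy)phenyl]-3-(methoxycarbonyl)-4-oxo-4H-pyran-2-yl}-5-hydroxy-3-phenylhexanoate F2 as a diastereomer mixture. Oxidation with Dess–Martin periodinane in CH2Cl2 then delivers 16.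

3. Step 6. The magnesium enolate may add in conjugate fashion to the ynoyl chloride instead of being acylated, or the ynone may close in the 5-exo mode or through the wrong oxygen. Fallback, from 11 (and 8) back to 14: the alkyne is replaced by a β-chlorovinyl unit so that ring closure is an addition–elimination that can only be six-membered.
   - Hydrochlorination of 11 (LiCl, AcOH, 80 °C, anti addition) should give (2Z)-3-[4-(benzyloxy)phenyl]-3-chloroprop-2-enoic acid F3.
   - (COCl)2 with catalytic DMF converts it into (2Z)-3-[4-(benzyloxy)phenyl]-3-chloroprop-2-enoyl chloride F4.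
   - F4 C-acylates the magnesium enolate of 8 (MgCl2, pyridine, CH2Cl2) to 7-tert-butyl 1-methyl (5R)-2-{(2Z)-3-[4-(benzyloxy)phenyl]-3-chloroprop-2-enoyl}-3-oxo-5-phenylheptanedioate F5.
   - Et3N then closes the pyranone by intramolecular displacement of chloride, giving 14.

Further compounds
F1 | step 9 | tert-butyl (3R)-3-{2-[4-(benzyloxy)phenyl]-5,7-dihydroxy-4-oxo-4H-chromen-8-yl}-3-phenylpropanoate | CC(C)(C)OC(=O)C[C@H](c1ccccc1)c1c(O)cc(O)c2c(=O)cc(-c3ccc(OCc4ccccc4)cc3)oc12
F2 | step 7 | tert-butyl (3S)-4-{6-[4-(benzyloxy)phenyl]-3-(methoxycarbonyl)-4-oxo-4H-pyran-2-yl}-5-hydroxy-3-phenylhexanoate | CC(C)(C)OC(=O)C[C@H](c1ccccc1)C(C(C)O)c1oc(-c2ccc(OCc3ccccc3)cc2)cc(=O)c1C(=O)OC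
F3 | step 6 | (2Z)-3-[4-(benzyloxy)phenyl]-3-chloroprop-2-enoic acid | OC(=O)/C=C(\Cl)c1ccc(OCc2ccccc2)cc1
F4 | step 6 | (2Z)-3-[4-(benzyloxy)phenyl]-3-chloroprop-2-enoyl chloride | O=C(Cl)/C=C(\Cl)c1ccc(OCc2ccccc2)cc1
F5 | step 6 | 7-tert-butyl 1-methyl (5R)-2-{(2Z)-3-[4-(benzyloxy)phenyl]-3-chloroprop-2-enoyl}-3-oxo-5-phenylheptanedioate | CC(C)(C)OC(=O)C[C@H](c1ccccc1)CC(=O)C(C(=O)OC)C(=O)/C=C(\Cl)c1ccc(OCc2ccccc2)cc1
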